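**Retrosynthetic overview**

- Working numbering (bicyclo[3.2.1]octane, used in all names and descriptors of bicyclic compounds): C1 methoxy bridgehead, C2 carbinol, C3=C4 enol ether, C5 allyl bridgehead, C6 methyl carbon, C7 aryl carbon, C8 ketone. The route rests on quaternary C5, which is α to the C8 ketone and bonded to methyl-bearing C6.
- Key disconnection C5–C6: 5-exo attack of the C5 α-keto radical (from the tertiary C5 bromide) on the vinyl group held on C7 closes the five-membered ring C5–C8–C1–C7–C6 last. The six-membered ring is that of cyclohexane-1,3-dione.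
- C1–C7 and both stereocentres come from a Claisen rearrangement of an (S)-allylic enol ether of 2-methoxycyclohexane-1,3-dione (chirality transfer from a Corey–Bakshi–Shibata reduction); the alkene methyl it leaves is removed by ethenolysis.
- A silyl enol ether made before the rearrangement marks the C8/C5 side, so allyl and bromine go to C5 with C2 left as a free ketone.
- After ring closure: C3 oxidation to the diosphenol, O-methylation, exo-face Luche reduction at C2, desilylation.

Key step: step 11

Remark: Ar = 3-methoxy-4-[(triisopropylsilyl)oxy]phenyl in all names. The enolate of a C2-ketal ketone bearing the C1 methoxy group would be a β-alkoxy enolate open to loss of methoxide, so C1 is made quaternary at the 1,3-dicarbonyl stage and no C2 ketal is used.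

**Route**

Step 1
Reactants: 1 dehydrozingerone
Product: 2 (E)-4-Ar-but-3-en-2-one
Conditions: iPr3SiCl, imidazole, DMF, rt
Reagents that add atoms: chlorotriisopropylsilane, CC(C)[Si](Cl)(C(C)C)C(C)C
Why: Silyl ether formation at the phenol; the triisopropylsilyl group is chosen because it should withstand the alkoxide, amide-base, carbonate and borohydride steps that follow and leaves with fluoride at the end.

Step 2
Reactants: 2 (E)-4-Ar-but-3-en-2-one
Product: 3 (2S,3E)-4-Ar-but-3-en-2-ol
Conditions: (R)-2-methyl-CBS-oxazaborolidine (0.2 equiv), catecholborane, PhMe, −78 °C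
Reagents that add atoms: none
Why: Corey–Bakshi–Shibata reduction, 1,2-selective on the enone; with the styryl group as the large substituent the (R)-catalyst should deliver hydride to the face that gives the (S)-alcohol, the centre later relayed to C1 and C7.

Step 3
Reactants: 4 cyclohexane-1,3-dione
Product: 5 2-diazocyclohexane-1,3-dione
Conditions: 4-acetamidobenzenesulfonyl azide, Et3N, MeCN, 0 °C to rt
Reagents that add atoms: 4-acetamidobenzenesulfonyl azide, CC(=O)Nc1ccc(cc1)S(=O)(=O)N=[N+]=[N-]
Why: Regitz diazo transfer to the doubly activated carbon between the two carbonyl groups.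

Step 4
Reactants: 5 2-diazocyclohexane-1,3-dione
Product: 6 2-methoxycyclohexane-1,3-dione (enol form, 3-hydroxy-2-methoxycyclohex-2-en-1-one)
Conditions: Rh2(OAc)4 (1 mol%), MeOH, PhH, 80 °C
Reagents that add atoms: methanol, CO
Why: Rhodium-carbenoid O–H insertion into methanol installs the future C1 methoxy group before any stereocentre exists.

Step 5
Reactants: 6 2-methoxycyclohexane-1,3-dione
Product: 7 3-chloro-2-methoxycyclohex-2-en-1-one
Conditions: (COCl)2, DMF (cat.), CH2Cl2, 0 °C to rt
Reagents that add atoms: oxalyl chloride, O=C(Cl)C(=O)Cl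
Why: Conversion of the vinylogous acid into the vinylogous acid chloride (Vilsmeier-type activation); the symmetric dione allows only one product.

Step 6
Reactants: 3 (2S,3E)-4-Ar-but-3-en-2-ol; 7 3-chloro-2-methoxycyclohex-2-en-1-one
Product: 8 2-methoxy-3-{[(2S,3E)-4-Ar-but-3-en-2-yl]oxy}cyclohex-2-en-1-one
Conditions: 3, NaH, THF, 0 °C; then 7, 0 °C to rt
Reagents that add atoms: none
Why: Addition–elimination of the sodium alkoxide at the β-carbon of the β-chloro enone (vinylogous ester formation); the carbinol C–O bond is not touched, so the (S) configuration is kept.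

Step 7
Reactants: 8 2-methoxy-3-{[(2S,3E)-4-Ar-but-3-en-2-yl]oxy}cyclohex-2-en-1-one; 9 allyl bromide
Product: 11 1-allyl-2-[(tert-butyldimethylsilyl)oxy]-3-methoxy-4-{[(2S,3E)-4-Ar-but-3-en-2-yl]oxy}cyclohexa-1,3-diene, via 6-allyl enone 10 (not isolated)
Conditions: LiN(iPr)2, THF, −78 °C; 9, −78 to −20 °C; then LiN(iPr)2, −78 °C; tBuMe2SiCl, DMPU, −78 to 0 °C
Reagents that add atoms: tert-butyldimethylsilyl chloride, CC(C)(C)[Si](C)(C)Cl
Why: Stork–Danheiser chemistry used twice, kinetic α′-deprotonation and allylation at C5, then a second α′-deprotonation and O-silylation, which gives the cross-conjugated silyl dienol ether and marks the carbonyl next to the allyl carbon as the future C8.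

Step 8
Reactants: 11 silyl dienol ether
Product: 12 (2S)-4-allyl-3-[(tert-butyldimethylsilyl)oxy]-2-methoxy-2-[(1S,2E)-1-Ar-but-2-en-1-yl]cyclohex-3-en-1-one
Conditions: PhMe, 2,6-di-tert-butylpyridine (0.1 equiv), 100 °C
Reagents that add atoms: none
Why: Claisen [3,3] rearrangement through a chair transition state with the carbinol methyl and the aryl group pseudo-equatorial, so the (S) centre fixes the face of C1 that is attacked and C1 and C7 form together with the aryl group anti to C8 across the new bond (the relation that later puts it endo), while the former enol ether carbon becomes the C2 ketone and the silyl enol ether keeps C8/C5 distinct.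

Step 9
Reactants: 12 Claisen product
Product: 13 (2S)-4-allyl-3-[(tert-butyldimethylsilyl)oxy]-2-methoxy-2-[(1S)-1-Ar-prop-2-en-1-yl]cyclohex-3-en-1-one
Conditions: ethylene (5 bar), second-generation Hoveyda–Grubbs catalyst RuCl2(=CH-C6H4-2-OiPr)(SIMes) (5 mol%), PhMe, 40 °C
Reagents that add atoms: ethylene, C=C
Why: Olefin cross-metathesis with ethylene (ethenolysis) trims the propenyl group to vinyl with loss of propene; the allyl group only exchanges degenerately, the tetrasubstituted silyl enol ether is inert, and ring closure between the two alkenes would need a bridgehead enol ether double bond.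

Step 10
Reactants: 13 vinyl silyl enol ether
Product: 14 (2R)-4-allyl-4-bromo-2-methoxy-2-[(1S)-1-Ar-prop-2-en-1-yl]cyclohexane-1,3-dione (both C4 epimers; ring C4 is C5 of the working numbering)
Conditions: N-bromosuccinimide, NaHCO3, THF, −78 °C
Reagents that add atoms: N-bromosuccinimide, O=C1CCC(=O)N1Br
Why: Electrophilic bromination of a silyl enol ether, regiospecific at C5 because the enol ether was fixed in step 7 and far faster than attack on the terminal alkenes or the arene; either C5 epimer serves.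

Step 11
Reactants: 14 tertiary bromide
Product: 15 (1R,5R,6R,7S)-5-allyl-7-Ar-1-methoxy-6-methylbicyclo[3.2.1]octane-2,8-dione
Conditions: (Me3Si)3SiH (1.3 equiv) and AIBN (0.2 equiv) added over 6 h to 14 and tert-dodecanethiol (0.3 equiv), PhH (0.01 M), 80 °C
Reagents that add atoms: none
Why: The silyl radical abstracts bromine from either C5 epimer, and the planar, electrophilic tertiary α-keto radical adds through its axial lobe to the internal vinyl carbon C6 of the axial C1 arm; the primary radical then takes hydrogen from the thiol, which the silane regenerates (polarity-reversal catalysis). The closest known reaction type is the 5-exo closure of cyclic α-keto and β-dicarbonyl radicals (from α-halo ketones with tin or silicon hydrides, or by manganese triacetate oxidation) onto a neighbouring alkene arm to give bicyclo[3.2.1]octan-8-ones. The five-membered ring C5–C8–C1–C7–C6 closes 5-exo-trig and completes the bicycle; C5 can bond only on the face that carries the arm, so its configuration follows from C1, and C6 is set in a chair-like transition state with the CH2 terminus exo, away from the endo aryl group (methyl trans to aryl). Three selectivities are needed. The first, 5-exo over 6-endo attack, is the weak point: a radical with its carbonyl inside the forming ring tends to close at the terminal carbon, and here only the short C5–C6 contact in the diaxial conformer and the flat C2 carbonyl, which makes room for the endo aryl group, favour 5-exo. The other two are trans methyl/aryl, secured by the C1/C7 configuration from step 8, and hydrogen transfer to the nucleophilic primary radical before it adds to the C5 allyl group, sought through the thiol (fast toward alkyl radicals, slow toward the α-keto radical) and slow addition of the silane.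

Step 12
Reactants: 15 bicyclic 2,8-dione
Product: 16 5-allyl-7-Ar-3-hydroxy-1-methoxy-6-methylbicyclo[3.2.1]octane-2,8-dione (C1, C5, C6, C7 as in 15; both C3 epimers)
Conditions: LiN(SiMe3)2, THF, −78 °C; 2-(phenylsulfonyl)-3-phenyloxaziridine, −78 °C; NH4Cl (aq)
Reagents that add atoms: 2-(phenylsulfonyl)-3-phenyloxaziridine, O=S(=O)(c1ccccc1)N1OC1c1ccccc1
Why: Enolate hydroxylation with a Davis oxaziridine; C3 is the only enolisable position because C1 and C5 are quaternary, and the C3 configuration is of no consequence.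

Step 13
Reactants: 16 α-ketol
Product: 17 5-allyl-7-Ar-3-hydroxy-1-methoxy-6-methylbicyclo[3.2.1]oct-3-ene-2,8-dione (diosphenol; C1, C5, C6, C7 as in 15)
Conditions: Dess–Martin periodinane, NaHCO3, CH2Cl2, 0 °C to rt
Reagents that add atoms: none
Why: Dess–Martin oxidation of the α-ketol to the 2,3-dione, which can enolise only toward C4 and is expected as the diosphenol.

Step 14
Reactants: 17 diosphenol
Product: 18 5-allyl-7-Ar-1,3-dimethoxy-6-methylbicyclo[3.2.1]oct-3-ene-2,8-dione (C1, C5, C6, C7 as in 15)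
Conditions: Me2SO4, K2CO3, acetone, rt
Reagents that add atoms: dimethyl sulfate, COS(=O)(=O)OC
Why: O-Alkylation of the diosphenol enol oxygen (Williamson-type) gives the C3 methyl enol ether, the only enol ether the dione can form.

Step 15
Reactants: 18 α-methoxy enone
Product: 19 (1R,2S,5R,6R,7S)-5-allyl-7-Ar-2-hydroxy-1,3-dimethoxy-6-methylbicyclo[3.2.1]oct-3-en-8-one
Conditions: NaBH4, CeCl3·7H2O, MeOH, −78 °C
Reagents that add atoms: none
Why: Luche 1,2-reduction of the enone carbonyl; hydride should come from the exo face (the side of the C8 bridge) because the endo face is covered by the C7 aryl group, giving the (2S) carbinol, while the C8 ketone is flanked by two quaternary carbons and reversibly masked as a hemiketal in CeCl3/MeOH.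

Step 16
Reactants: 19 silyl ether of the target
Product: 20 (1R,2S,5R,6R,7S)-5-allyl-2-hydroxy-7-(4-hydroxy-3-methoxyphenyl)-1,3-dimethoxy-6-methylbicyclo[3.2.1]oct-3-en-8-one (CNP0330966.1)
Conditions: Bu4NF, AcOH, THF, 0 °C
Reagents that add atoms: none
Why: Fluoride cleavage of the aryl silyl ether, buffered with acetic acid so that the β-hydroxy ketone is not opened by retro-aldol reaction.

**Compound list**

1 | dehydrozingerone, (E)-4-(4-hydroxy-3-methoxyphenyl)but-3-en-2-one | CC(=O)/C=C/c1ccc(O)c(OC)c1 | starting material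
2 | (E)-4-Ar-but-3-en-2-one | CC(=O)/C=C/c1ccc(O[Si](C(C)C)(C(C)C)C(C)C)c(OC)c1 | intermediate
3 | (2S,3E)-4-Ar-but-3-en-2-ol | C[C@H](O)/C=C/c1ccc(O[Si](C(C)C)(C(C)C)C(C)C)c(OC)c1 | intermediate
4 | cyclohexane-1,3-dione | O=C1CCCC(=O)C1 | starting material
5 | 2-diazocyclohexane-1,3-dione | [N-]=[N+]=C1C(=O)CCCC1=O | intermediate
6 | 2-methoxycyclohexane-1,3-dione (enol form) | COC1=C(O)CCCC1=O | intermediate
7 | 3-chloro-2-methoxycyclohex-2-en-1-one | COC1=C(Cl)CCCC1=O | intermediate
8 | 2-methoxy-3-{[(2S,3E)-4-Ar-but-3-en-2-yl]oxy}cyclohex-2-en-1-one | C[C@H](OC1=C(OC)C(=O)CCC1)/C=C/c1ccc(O[Si](C(C)C)(C(C)C)C(C)C)c(OC)c1 | intermediate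
9 | allyl bromide | C=CCBr | starting material
10 | 6-allyl-2-methoxy-3-{[(2S,3E)-4-Ar-but-3-en-2-yl]oxy}cyclohex-2-en-1-one (both C6 epimers; not isolated) | C[C@H](OC1=C(OC)C(=O)C(CC=C)CC1)/C=C/c1ccc(O[Si](C(C)C)(C(C)C)C(C)C)c(OC)c1 | intermediate
11 | 1-allyl-2-[(tert-butyldimethylsilyl)oxy]-3-methoxy-4-{[(2S,3E)-4-Ar-but-3-en-2-yl]oxy}cyclohexa-1,3-diene | C[C@H](OC1=C(OC)C(O[Si](C)(C)C(C)(C)C)=C(CC=C)CC1)/C=C/c1ccc(O[Si](C(C)C)(C(C)C)C(C)C)c(OC)c1 | intermediate
12 | (2S)-4-allyl-3-[(tert-butyldimethylsilyl)oxy]-2-methoxy-2-[(1S,2E)-1-Ar-but-2-en-1-yl]cyclohex-3-en-1-one | C=CCC=1CCC(=O)[C@](OC)([C@@H](/C=C/C)c2ccc(O[Si](C(C)C)(C(C)C)C(C)C)c(OC)c2)C=1O[Si](C)(C)C(C)(C)C | intermediate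
13 | (2S)-4-allyl-3-[(tert-butyldimethylsilyl)oxy]-2-methoxy-2-[(1S)-1-Ar-prop-2-en-1-yl]cyclohex-3-en-1-one | C=CCC=1CCC(=O)[C@](OC)([C@@H](C=C)c2ccc(O[Si](C(C)C)(C(C)C)C(C)C)c(OC)c2)C=1O[Si](C)(C)C(C)(C)C | intermediate
14 | (2R)-4-allyl-4-bromo-2-methoxy-2-[(1S)-1-Ar-prop-2-en-1-yl]cyclohexane-1,3-dione (both C4 epimers) | C=CCC1(Br)CCC(=O)[C@](OC)([C@@H](C=C)c2ccc(O[Si](C(C)C)(C(C)C)C(C)C)c(OC)c2)C1=O | intermediate
15 | (1R,5R,6R,7S)-5-allyl-7-Ar-1-methoxy-6-methylbicyclo[3.2.1]octane-2,8-dione | C=CC[C@@]12CCC(=O)[C@@](OC)(C1=O)[C@H](c1ccc(O[Si](C(C)C)(C(C)C)C(C)C)c(OC)c1)[C@H]2C | intermediate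
16 | 5-allyl-7-Ar-3-hydroxy-1-methoxy-6-methylbicyclo[3.2.1]octane-2,8-dione (C1, C5, C6, C7 as in 15; both C3 epimers) | C=CC[C@@]12CC(O)C(=O)[C@@](OC)(C1=O)[C@H](c1ccc(O[Si](C(C)C)(C(C)C)C(C)C)c(OC)c1)[C@H]2C | intermediate
17 | 5-allyl-7-Ar-3-hydroxy-1-methoxy-6-methylbicyclo[3.2.1]oct-3-ene-2,8-dione (C1, C5, C6, C7 as in 15) | C=CC[C@@]12C=C(O)C(=O)[C@@](OC)(C1=O)[C@H](c1ccc(O[Si](C(C)C)(C(C)C)C(C)C)c(OC)c1)[C@H]2C | intermediate
18 | 5-allyl-7-Ar-1,3-dimethoxy-6-methylbicyclo[3.2.1]oct-3-ene-2,8-dione (C1, C5, C6, C7 as in 15) | C=CC[C@@]12C=C(OC)C(=O)[C@@](OC)(C1=O)[C@H](c1ccc(O[Si](C(C)C)(C(C)C)C(C)C)c(OC)c1)[C@H]2C | intermediate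
19 | (1R,2S,5R,6R,7S)-5-allyl-7-Ar-2-hydroxy-1,3-dimethoxy-6-methylbicyclo[3.2.1]oct-3-en-8-one | C=CC[C@@]12C=C(OC)[C@H](O)[C@@](OC)(C1=O)[C@H](c1ccc(O[Si](C(C)C)(C(C)C)C(C)C)c(OC)c1)[C@H]2C | intermediate
20 | (1R,2S,5R,6R,7S)-5-allyl-2-hydroxy-7-(4-hydroxy-3-methoxyphenyl)-1,3-dimethoxy-6-methylbicyclo[3.2.1]oct-3-en-8-one | C=CC[C@@]12C=C(OC)[C@H](O)[C@@](OC)(C1=O)[C@H](c1ccc(O)c(OC)c1)[C@H]2C | target

**Step count and risks**

Total step count: 16. Longest linear sequence: 14 steps (steps 3 to 16, from cyclohexane-1,3-dione).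

Steps most likely to fail:

1. Step 11. The C5 radical may close at the terminal vinyl carbon (6-endo) to a bicyclo[3.3.1]nonane, and the primary radical may add to the C5 allyl group before hydrogen transfer. Fallback: block the alkene terminus so that only C6 can be attacked, setting out from 8 and coming back at 15.
   - α′-Chlorination of 8 (LiN(iPr)2, then C2Cl6) in place of the allylation gives the 6-chloro enone F1.
   - Thermal Claisen rearrangement of F1 (xylene, 140 °C) gives the 4-chloro-1,3-dione F2 with the same C1/C7 outcome.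
   - As no other alkene is present, ozonolysis (O3, then Me2S) cuts the propenyl group to the aldehyde F3, and CBr4/PPh3 turns it into the 2,2-dibromovinyl compound F4.
   - Allylation of the chloro ketone enolate (LiN(SiMe3)2, allyl iodide) gives the tertiary chloride F5.
   - With (Me3Si)3SiH (about 4 equiv), thiol and AIBN, F5 should close 5-exo only, since the terminal carbon is fully substituted as in the known closures onto prenyl-type alkenes. The CHBr2 group formed is reduced on to CH3 in the same flask, which gives 15.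

2. Step 15. Hydride may also attack the C8 ketone (poor chemoselectivity between the two carbonyl groups). Fallback: accept reduction of both and restore C8, setting out from 18 and coming back at 20.
   - iBu2AlH (excess, CH2Cl2, −78 °C) gives the 2,8-diol F6.
   - The less hindered C2 hydroxyl is silylated (tBuMe2SiOTf, 2,6-lutidine, −78 °C) to the mono-silyl ether F7.
   - Dess–Martin oxidation of the remaining C8 carbinol gives the 8-ketone F8.
   - Bu4NF/AcOH removes both silyl groups and gives 20.

3. Step 8. Chirality transfer may be eroded by ionisation of the electron-rich secondary allylic ether, or by a competing boat pathway. Fallback: use a primary allylic ether and separate enantiomers, setting out from 7 and coming back at 13 (step 9 is then not needed).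
   - Coniferyl alcohol is silylated at the phenol (NaH, 1 equiv, then iPr3SiCl) to 4-O-triisopropylsilyl coniferyl alcohol F9.
   - Its sodium alkoxide and 7 give the primary vinylogous ester F10.
   - Allylation and silylation as in step 7 give the silyl dienol ether F11.
   - Thermal Claisen rearrangement through the same chair gives 13 directly, together with its enantiomer F12; the two are separated by preparative chromatography on a chiral stationary phase.

**Further compounds**

F1 | step 11 | 6-chloro-2-methoxy-3-{[(2S,3E)-4-Ar-but-3-en-2-yl]oxy}cyclohex-2-en-1-one (both C6 epimers) | C[C@H](OC1=C(OC)C(=O)C(Cl)CC1)/C=C/c1ccc(O[Si](C(C)C)(C(C)C)C(C)C)c(OC)c1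
F2 | step 11 | 4-chloro-2-methoxy-2-[(1S,2E)-1-Ar-but-2-en-1-yl]cyclohexane-1,3-dione (C2 and side-chain C1 as in 14; both C4 epimers) | ClC1CCC(=O)[C@](OC)([C@@H](/C=C/C)c2ccc(O[Si](C(C)C)(C(C)C)C(C)C)c(OC)c2)C1=O
F3 | step 11 | 2-Ar-2-(3-chloro-1-methoxy-2,6-dioxocyclohexyl)acetaldehyde (configured as F2) | ClC1CCC(=O)[C@](OC)([C@@H](C=O)c2ccc(O[Si](C(C)C)(C(C)C)C(C)C)c(OC)c2)C1=O
F4 | step 11 | 4-chloro-2-(3,3-dibromo-1-Ar-prop-2-en-1-yl)-2-methoxycyclohexane-1,3-dione (configured as F2) | ClC1CCC(=O)[C@](OC)([C@@H](C=C(Br)Br)c2ccc(O[Si](C(C)C)(C(C)C)C(C)C)c(OC)c2)C1=O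
F5 | step 11 | 4-allyl-4-chloro-2-(3,3-dibromo-1-Ar-prop-2-en-1-yl)-2-methoxycyclohexane-1,3-dione (configured as F2; both C4 epimers) | C=CCC1(Cl)CCC(=O)[C@](OC)([C@@H](C=C(Br)Br)c2ccc(O[Si](C(C)C)(C(C)C)C(C)C)c(OC)c2)C1=O
F6 | step 15 | 5-allyl-7-Ar-1,3-dimethoxy-6-methylbicyclo[3.2.1]oct-3-ene-2,8-diol (C1, C2, C5, C6, C7 as in 19; C8 either way) | C=CC[C@@]12C=C(OC)[C@H](O)[C@@](OC)(C1O)[C@H](c1ccc(O[Si](C(C)C)(C(C)C)C(C)C)c(OC)c1)[C@H]2C
F7 | step 15 | 5-allyl-7-Ar-2-[(tert-butyldimethylsilyl)oxy]-1,3-dimethoxy-6-methylbicyclo[3.2.1]oct-3-en-8-ol | C=CC[C@@]12C=C(OC)[C@H](O[Si](C)(C)C(C)(C)C)[C@@](OC)(C1O)[C@H](c1ccc(O[Si](C(C)C)(C(C)C)C(C)C)c(OC)c1)[C@H]2C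
F8 | step 15 | 5-allyl-7-Ar-2-[(tert-butyldimethylsilyl)oxy]-1,3-dimethoxy-6-methylbicyclo[3.2.1]oct-3-en-8-one | C=CC[C@@]12C=C(OC)[C@H](O[Si](C)(C)C(C)(C)C)[C@@](OC)(C1=O)[C@H](c1ccc(O[Si](C(C)C)(C(C)C)C(C)C)c(OC)c1)[C@H]2C
F9 | step 8 | (2E)-3-Ar-prop-2-en-1-ol (4-O-triisopropylsilyl coniferyl alcohol) | OC/C=C/c1ccc(O[Si](C(C)C)(C(C)C)C(C)C)c(OC)c1
F10 | step 8 | 2-methoxy-3-{[(2E)-3-Ar-prop-2-en-1-yl]oxy}cyclohex-2-en-1-one | COC1=C(OC/C=C/c2ccc(O[Si](C(C)C)(C(C)C)C(C)C)c(OC)c2)CCCC1=O
F11 | step 8 | 1-allyl-2-[(tert-butyldimethylsilyl)oxy]-3-methoxy-4-{[(2E)-3-Ar-prop-2-en-1-yl]oxy}cyclohexa-1,3-diene | C=CCC1=C(O[Si](C)(C)C(C)(C)C)C(OC)=C(OC/C=C/c2ccc(O[Si](C(C)C)(C(C)C)C(C)C)c(OC)c2)CC1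
F12 | step 8 | (2R)-4-allyl-3-[(tert-butyldimethylsilyl)oxy]-2-methoxy-2-[(1R)-1-Ar-prop-2-en-1-yl]cyclohex-3-en-1-one (enantiomer of 13) | C=CCC=1CCC(=O)[C@@](OC)([C@H](C=C)c2ccc(O[Si](C(C)C)(C(C)C)C(C)C)c(OC)c2)C=1O[Si](C)(C)C(C)(C)C
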